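## Retrosynthetic overview
1. Locants of the carbocycle: C1' (quaternary oxirane C bearing the drimenyl CH2), C2' (oxirane CH), C3' (C=O), C4' (C–CH2O), C5' (=CH), C6' (C=O). The last bond made is the ester between alcohol 17 and the HMG half-ester 21.
2. Carbocycle: cut its only alkene C4'=C5' and lower C3'/C6' to carbinols. This gives the acyclic cis-epoxy diol-diene 14. In the forward direction, RCM and double oxidation run in one flask (14 → 16).
3. Enabling feature: C4'=C5' lies opposite the C1'–C2' bond that the carbocycle shares with the cis-fused oxirane, and both ketones flank it. The oxirane therefore holds the two alkenyl-carbinol arms syn, and both carbinol centres vanish on oxidation.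
4. Oxirane: made earlier on a temporary butenolide 11 (ring C6'–C1'=C2'–C3'–O, not in the target). The butenolide fixes the Z geometry and relays a sacrificial C3' carbinol centre to C1'/C2'. The lactone is then cleaved with a vinyl nucleophile.
5. Ring order: decalin rings (bought with sclareolide) → temporary butenolide (step 8, opened in step 10) → oxirane (step 9) → six-membered carbocycle (step 11, last ring).

Key step: step 11

Assumption: for ProPhenol and the Shi ketone the antipode that gives the drawn configuration is meant, and pig liver esterase is taken to cleave the pro-R ester group of 18.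

## Route

Step 1
Reactants: 1 (+)-sclareolide
Product: 2 sclareolide lactol (γ-lactol, C12 epimers)
Conditions: DIBAL-H (1.1 equiv), CH2Cl2, −78 °C; Rochelle salt
Reagents that add atoms: none
Why: Partial DIBAL-H reduction of a γ-lactone stops at the aluminium lactolate at −78 °C, and no decalin stereocentre is touched (the new anomeric centre is lost in step 2).

Step 2
Reactants: 2 sclareolide lactol
Product: 3 11-ethynyldriman-8α-ol
Conditions: dimethyl (1-diazo-2-oxopropyl)phosphonate, K2CO3, MeOH, rt
Reagents that add atoms: dimethyl (1-diazo-2-oxopropyl)phosphonate COP(=O)(OC)C(=[N+]=[N-])C(C)=O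
Why: Ohira–Bestmann (Seyferth–Gilbert) homologation acts on the hydroxy-aldehyde tautomer of the lactol and turns CH=O into C≡CH without touching C9, which is β to the carbonyl.

Step 3
Reactants: 3 11-ethynyldriman-8α-ol
Product: 4 11-ethynyldrim-8(12)-ene
Conditions: SOCl2, pyridine, CH2Cl2, −78 °C
Reagents that add atoms: none
Why: Chlorosulfite E2 dehydration of the equatorial tertiary alcohol, in which only a C–H of the axial methyl group can align anti-periplanar to C–O, so the exocyclic 8(12)-alkene should prevail.

Step 4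
Reactants: 5 2-methylenepropane-1,3-diol
Product: 6 2-[(tert-butyldimethylsilyloxy)methyl]prop-2-en-1-ol
Conditions: NaH (1.0 equiv), THF, 0 °C; TBSCl (1.0 equiv), rt
Reagents that add atoms: TBSCl CC(C)(C)[Si](C)(C)Cl
Why: Monosilylation of a symmetrical diol through its sparingly soluble monosodium alkoxide.

Step 5
Reactants: 6 2-[(tert-butyldimethylsilyloxy)methyl]prop-2-en-1-ol
Product: 7 2-[(tert-butyldimethylsilyloxy)methyl]acrolein
Conditions: MnO2, CH2Cl2, rt
Reagents that add atoms: none
Why: Allylic alcohol oxidation with MnO2 stops cleanly at the enal.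

Step 6
Reactants: 4 11-ethynyldrim-8(12)-ene; 7 2-[(tert-butyldimethylsilyloxy)methyl]acrolein
Product: 8 (3'S)-propargylic alcohol drimenyl-CH2–C≡C–CH(OH)–C(=CH2)CH2OTBS
Conditions: Me2Zn, ProPhenol (20 mol %), Ph3PO (40 mol %), toluene, 0 °C
Reagents that add atoms: none
Why: Dinuclear zinc–ProPhenol alkynylation of an α,β-unsaturated aldehyde, in which the catalyst binds the alkynylzinc and the aldehyde and sets the sacrificial C3' carbinol centre.

Step 7
Reactants: 8 (3'S)-propargylic alcohol
Product: 10 (3'S,Z)-vinyl iodide (iodine on C1' cis to the C3' carbinol), via cyclic sodium alkenylalanate 9 (not isolated)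
Conditions: Red-Al, THF, 0 °C → rt; then I2, THF, −78 °C
Reagents that add atoms: Red-Al [Na+].COCCO[AlH2-]OCCOC; iodine II
Why: Hydroxyl-directed trans-hydroalumination puts Al on the distal alkyne carbon in a five-membered alanate, and iodinolysis with retention gives the Z-γ-iodo allylic alcohol with C3' untouched.

Step 8
Reactants: 10 (3'S,Z)-vinyl iodide
Product: 11 butenolide 3-(drim-8(12)-en-11-yl)-5-[3-(TBSO)prop-1-en-2-yl]furan-2(5H)-one
Conditions: PdCl2(PPh3)2 (5 mol %), CO (1 atm), K2CO3, THF, 50 °C
Reagents that add atoms: carbon monoxide [C-]#[O+]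
Why: Palladium-catalysed carbonylative lactonisation (oxidative addition with retention, CO insertion, capture by the cis hydroxyl) brings in C6' and locks C6' and C3' cis in a temporary ring.

Step 9
Reactants: 11 butenolide
Product: 12 α,β-epoxy-γ-lactone (oxirane on C1'–C2', anti to the C3' substituent)
Conditions: aq NaOCl, pyridine, 0 °C
Reagents that add atoms: sodium hypochlorite [Na+].[O-]Cl
Why: Weitz–Scheffer-type nucleophilic epoxidation in which hypochlorite adds to the unsubstituted C2' from the ring face opposite the C3' substituent and the enolate closes on oxygen, so C3' sets both C1' and C2', while the weakly basic nucleophilic oxidant should spare the C3'–H and the isolated alkenes.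

Step 10
Reactants: 12 α,β-epoxy-γ-lactone
Product: 14 cis-epoxy diol-diene (C6' epimers), via diisobutylaluminium lactolate 13 (not isolated)
Conditions: DIBAL-H (1.1 equiv), CH2Cl2, −78 °C; then CH2=CHMgBr, THF, −78 → 0 °C
Reagents that add atoms: DIBAL-H CC(C)C[AlH]CC(C)C; vinylmagnesium bromide C=C[Mg]Br
Why: One-pot lactone reduction and Grignard addition opens the temporary ring and installs C5', and the new C6' carbinol centre may form as a mixture because step 11 erases it.

Step 11
Reactants: 14 cis-epoxy diol-diene
Product: 16 epoxy-ene-dione TBS ether, via epoxycyclohexenediol 15 (not isolated)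
Conditions: Grubbs II (5 mol %), 1,4-benzoquinone (10 mol %), CH2Cl2 (2 mM), 40 °C; then DMP (2.5 equiv), rt, same flask
Reagents that add atoms: none
Why: The Ru alkylidene loads on the monosubstituted C6' vinyl group, [2+2]/cycloreversion with the 1,1-disubstituted C4' olefin expels ethene and forms C4'=C5', and DMP added to the same flask oxidises both sacrificial carbinols, so an acyclic diol-diene becomes the complete epoxy-ene-dione core in one operation. The closest known reaction types are RCM of 1,7-octadiene-3,6-diol derivatives to conduritol-type cyclohexenediols and periodinane oxidation of cyclohex-2-ene-1,4-diols to ene-diones. One ring is closed, the six-membered carbocycle, by olefin metathesis at its only double bond, while the oxirane is already present and acts only as a cis clamp. No stereocentre is created: C1' and C2' (set in step 9) are carried through these neutral to weakly acidic conditions, and C3' and both C6' epimers are erased and converge on one product. The step needs chemoselectivity among three alkene types and cyclisation over oligomerisation, which is secured because the exocyclic C8 methylene is a hindered 1,1-disubstituted spectator, the cis-oxirane holds the two reacting arms syn, and high dilution favours the six-ring. Benzoquinone intercepts Ru–H species that would isomerise the allylic carbinols, and the only other alcohol is silylated.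

Step 12
Reactants: 16 epoxy-ene-dione TBS ether
Product: 17 primary alcohol (de-acyl compound, CH2OH on C4')
Conditions: HF·pyridine, THF, 0 °C
Reagents that add atoms: none
Why: Fluoride cleavage of a primary TBS ether under mildly acidic conditions that a base-sensitive epoxy-ene-dione should tolerate.

Step 13
Reactants: 18 dimethyl 3-hydroxy-3-methylglutarate
Product: 19 (S)-methyl hydrogen 3-hydroxy-3-methylglutarate
Conditions: pig liver esterase, phosphate buffer pH 7, 1 M NaOH (pH-stat), rt; then HCl
Reagents that add atoms: water O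
Why: Enzymatic desymmetrisation by hydrolysis of one enantiotopic ester group sets the quaternary carbinol centre of the side chain.

Step 14
Reactants: 19 (S)-methyl hydrogen 3-hydroxy-3-methylglutarate
Product: 20 tert-butyl methyl 3-hydroxy-3-methylglutarate (mixed diester)
Conditions: tert-butyl 2,2,2-trichloroacetimidate, CH2Cl2/cyclohexane, rt
Reagents that add atoms: tert-butyl 2,2,2-trichloroacetimidate CC(C)(C)OC(=N)C(Cl)(Cl)Cl
Why: Imidate esterification is triggered by the carboxylic acid itself, so the tertiary alcohol stays free and the stereocentre is untouched.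

Step 15
Reactants: 20 mixed diester
Product: 21 (R)-5-tert-butoxy-3-hydroxy-3-methyl-5-oxopentanoic acid
Conditions: LiOH (1.05 equiv), THF/H2O, 0 °C; then HCl
Reagents that add atoms: lithium hydroxide [Li+].[OH-]
Why: Chemoselective saponification of the methyl ester beside the hindered tert-butyl ester frees the arm that must carry the terpenoid.

Step 16
Reactants: 17 primary alcohol; 21 half-ester acid
Product: 22 tert-butyl ester of 4'-oxomacrophorin D
Conditions: DIC, DMAP (cat.), CH2Cl2, 0 °C → rt
Reagents that add atoms: none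
Why: Steglich esterification of the only hydroxyl group of 17, in which the tertiary alcohol of 21 is too hindered to compete.

Step 17
Reactants: 22 tert-butyl ester of 4'-oxomacrophorin D
Product: 24 4'-oxomacrophorin D, via bis(trimethylsilyl) derivative 23 (not isolated)
Conditions: TMSOTf, 2,6-lutidine, CH2Cl2, 0 °C; then aq citric acid, THF, rt
Reagents that add atoms: TMSOTf C[Si](C)(C)OS(=O)(=O)C(F)(F)F
Why: Silyl-triflate-mediated tert-butyl ester cleavage (loss of isobutene from the silylated ester) in a lutidine-buffered medium avoids protonating the exocyclic alkene, and the silyl ester and silyl ether hydrolyse on mild acidic work-up.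

## Compound list
1 | (+)-sclareolide | C[C@@]12CC[C@H]3C(C)(C)CCC[C@]3(C)[C@H]1CC(=O)O2 | starting material
2 | sclareolide lactol | C[C@@]12CC[C@H]3C(C)(C)CCC[C@]3(C)[C@H]1CC(O)O2 | intermediate
3 | 11-ethynyldriman-8α-ol | C[C@@]1(O)CC[C@H]2C(C)(C)CCC[C@]2(C)[C@H]1CC#C | intermediate
4 | 11-ethynyldrim-8(12)-ene | C=C1CC[C@H]2C(C)(C)CCC[C@]2(C)[C@H]1CC#C | intermediate
5 | 2-methylenepropane-1,3-diol | C=C(CO)CO | starting material
6 | 2-[(tert-butyldimethylsilyloxy)methyl]prop-2-en-1-ol | C=C(CO)CO[Si](C)(C)C(C)(C)C | intermediate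
7 | 2-[(tert-butyldimethylsilyloxy)methyl]acrolein | C=C(C=O)CO[Si](C)(C)C(C)(C)C | intermediate
8 | (3'S)-propargylic alcohol | C=C1CC[C@H]2C(C)(C)CCC[C@]2(C)[C@H]1CC#C[C@H](O)C(=C)CO[Si](C)(C)C(C)(C)C | intermediate
9 | cyclic sodium alkenylalanate | C=C1CC[C@H]2C(C)(C)CCC[C@]2(C)[C@H]1CC1=C[C@@H](C(=C)CO[Si](C)(C)C(C)(C)C)O[Al-]1(OCCOC)OCCOC.[Na+] | intermediate
10 | (3'S,Z)-vinyl iodide | C=C1CC[C@H]2C(C)(C)CCC[C@]2(C)[C@H]1C/C(I)=C/[C@H](O)C(=C)CO[Si](C)(C)C(C)(C)C | intermediate
11 | butenolide | C=C1CC[C@H]2C(C)(C)CCC[C@]2(C)[C@H]1CC1=C[C@@H](C(=C)CO[Si](C)(C)C(C)(C)C)OC1=O | intermediate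
12 | α,β-epoxy-γ-lactone | C=C1CC[C@H]2C(C)(C)CCC[C@]2(C)[C@H]1C[C@@]12O[C@@H]1[C@@H](C(=C)CO[Si](C)(C)C(C)(C)C)OC2=O | intermediate
13 | diisobutylaluminium lactolate | C=C1CC[C@H]2C(C)(C)CCC[C@]2(C)[C@H]1C[C@@]12O[C@@H]1[C@@H](C(=C)CO[Si](C)(C)C(C)(C)C)OC2O[Al](CC(C)C)CC(C)C | intermediate
14 | cis-epoxy diol-diene (C6' epimers) | C=C1CC[C@H]2C(C)(C)CCC[C@]2(C)[C@H]1C[C@@]2(C(O)C=C)O[C@@H]2[C@H](O)C(=C)CO[Si](C)(C)C(C)(C)C | intermediate
15 | epoxycyclohexenediol (C6' epimers) | C=C1CC[C@H]2C(C)(C)CCC[C@]2(C)[C@H]1C[C@@]12O[C@@H]1[C@H](O)C(CO[Si](C)(C)C(C)(C)C)=CC2O | intermediate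
16 | epoxy-ene-dione TBS ether | C=C1CC[C@H]2C(C)(C)CCC[C@]2(C)[C@H]1C[C@@]12O[C@@H]1C(=O)C(CO[Si](C)(C)C(C)(C)C)=CC2=O | intermediate
17 | primary alcohol (de-acyl compound) | C=C1CC[C@H]2C(C)(C)CCC[C@]2(C)[C@H]1C[C@@]12O[C@@H]1C(=O)C(CO)=CC2=O | intermediate
18 | dimethyl 3-hydroxy-3-methylglutarate | COC(=O)CC(C)(O)CC(=O)OC | starting material
19 | (S)-methyl hydrogen 3-hydroxy-3-methylglutarate | COC(=O)C[C@@](C)(O)CC(=O)O | intermediate
20 | tert-butyl methyl 3-hydroxy-3-methylglutarate | COC(=O)C[C@@](C)(O)CC(=O)OC(C)(C)C | intermediate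
21 | (R)-5-tert-butoxy-3-hydroxy-3-methyl-5-oxopentanoic acid | OC(=O)C[C@@](C)(O)CC(=O)OC(C)(C)C | intermediate
22 | tert-butyl ester of 4'-oxomacrophorin D | C=C1CC[C@H]2C(C)(C)CCC[C@]2(C)[C@H]1C[C@@]12O[C@@H]1C(=O)C(COC(=O)C[C@@](C)(O)CC(=O)OC(C)(C)C)=CC2=O | intermediate
23 | bis(trimethylsilyl) derivative | C=C1CC[C@H]2C(C)(C)CCC[C@]2(C)[C@H]1C[C@@]12O[C@@H]1C(=O)C(COC(=O)C[C@@](C)(O[Si](C)(C)C)CC(=O)O[Si](C)(C)C)=CC2=O | intermediate
24 | 4'-oxomacrophorin D | C=C1CC[C@H]2C(C)(C)CCC[C@]2(C)[C@H]1C[C@@]12O[C@@H]1C(=O)C(COC(=O)C[C@@](C)(O)CC(=O)O)=CC2=O | target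

## Step count and risks

Total step count: 17. Longest linear sequence: 12 (steps 1–3, 6–12, 16, 17).

**Step 9.**
- Risk: conjugate addition of hypochlorite to the α-alkylated butenolide may be slow. Base-mediated loss of the doubly activated C3'–H could then compete and scramble the controlling centre, and hypochlorous acid could chlorinate the isolated 1,1-disubstituted alkenes.
- Fallback (reagent-controlled electrophilic epoxidation on the opened ring): this sets out from 11 and returns at 12.
  - DIBAL-H (2.5 equiv, CH2Cl2, −78 → 0 °C) should give the Z-ene-diol F1.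
  - TESCl/imidazole should give the bis(triethylsilyl) ether F2.
  - Shi epoxidation (fructose-derived ketone, Oxone, K2CO3 buffer, MeCN/dimethoxymethane/H2O, 0 °C) should oxidise the only trisubstituted alkene to the epoxide F3.
  - PPTS/MeOH at 0 °C should remove both TES groups but not the TBS group, giving the epoxy diol F4.
  - TEMPO/PhI(OAc)2 should oxidise and close the 1,4-diol to 12.

**Step 11.**
- Risk: Ru–H isomerisation of the allylic carbinols to ketones, slow catalyst loading next to the quaternary C1', or oligomerisation before ring closure.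
- Fallback (lactone cleavage at the ketone level, enone metathesis): this sets out from 12 and returns at 16.
  - Vinyllithium/CeCl3 (THF, −78 °C) should give the hydroxy vinyl ketone F5.
  - RCM of this enone with the 1,1-disubstituted olefin (Hoveyda–Grubbs II, toluene, 80 °C, high dilution) should give the epoxyquinol F6.
  - DMP should oxidise the single remaining carbinol to 16.

**Step 17.**
- Risk: Lewis-acid-induced opening of the oxirane, or incomplete loss of the tert-butyl group before the ene-dione degrades.
- Fallback (no protecting group on the acid arm): this sets out from 17 and returns at 24.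
  - Acylation with 3-hydroxy-3-methylglutaric anhydride in toluene at −20 °C, with catalytic DMAP or a cinchona-alkaloid catalyst to bias the enantiotopic carbonyl groups, should give 24 directly.
  - The side-chain epimer F7 forms alongside it. It is a diastereomer and should be separable by reversed-phase HPLC.

Further compounds
F1 | step 9 | Z-ene-diol | C=C1CC[C@H]2C(C)(C)CCC[C@]2(C)[C@H]1C/C(CO)=C/[C@H](O)C(=C)CO[Si](C)(C)C(C)(C)C
F2 | step 9 | bis(triethylsilyl) ether | C=C1CC[C@H]2C(C)(C)CCC[C@]2(C)[C@H]1C/C(CO[Si](CC)(CC)CC)=C/[C@H](O[Si](CC)(CC)CC)C(=C)CO[Si](C)(C)C(C)(C)C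
F3 | step 9 | epoxide of the bis(triethylsilyl) ether | C=C1CC[C@H]2C(C)(C)CCC[C@]2(C)[C@H]1C[C@@]2(CO[Si](CC)(CC)CC)O[C@@H]2[C@H](O[Si](CC)(CC)CC)C(=C)CO[Si](C)(C)C(C)(C)C
F4 | step 9 | epoxy diol | C=C1CC[C@H]2C(C)(C)CCC[C@]2(C)[C@H]1C[C@@]2(CO)O[C@@H]2[C@H](O)C(=C)CO[Si](C)(C)C(C)(C)C
F5 | step 11 | hydroxy vinyl ketone | C=C1CC[C@H]2C(C)(C)CCC[C@]2(C)[C@H]1C[C@@]2(C(=O)C=C)O[C@@H]2[C@H](O)C(=C)CO[Si](C)(C)C(C)(C)C
F6 | step 11 | epoxyquinol | C=C1CC[C@H]2C(C)(C)CCC[C@]2(C)[C@H]1C[C@@]12O[C@@H]1[C@H](O)C(CO[Si](C)(C)C(C)(C)C)=CC2=O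
F7 | step 17 | side-chain epimer of 24 | C=C1CC[C@H]2C(C)(C)CCC[C@]2(C)[C@H]1C[C@@]12O[C@@H]1C(=O)C(COC(=O)C[C@](C)(O)CC(=O)O)=CC2=O
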